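The vessel was a stirred flask of constant volume in which starting material could meet reagent or itself, and the recipes differed in what stood in it first.

    starting material + protic impurity → quenched substrate (k1 = 1.42 /M/s)
    starting material → side product A (k2 = 0.00303 /s)
    reagent + target → over-reaction product (k3 = 0.332 /M/s)
    crystals ⇌ target, rate k4*(cs4 - [target]) while solid is left; crystals form when [target] > cs4 (cs4 = 36 mM, k4 = 0.201 /s)
    2 starting material → side product B (k5 = 2.10 /M/s)
    starting material + reagent → target (k6 = 1.03 /M/s)

all flasks: protic impurity 7.80 mM; time 1.0 min
- violet: starting material 0.039 M (fed, over 25 s); reagent 0.0429 M; all else is in the flask from the start; the feed brings no volume worth counting
- teal: starting material 0.039 M; reagent 0.0429 M; everything together at the start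
- amber: starting material 0.039 M; reagent 0.0429 M (fed, over 25 s); all else is in the flask from the start; the feed brings no volume worth counting

- percent here means starting material units held: one side product B counts as two
- what is said of target includes crystals
- a doubled species enters its step squared and goes two at a time
- crystals is a solid; its amount is given per volume of the solution
- run time (violet): 1.0 min

* the flask that comes out highest in amount of target, in percent of the starting material charged, or "all alike" when all lie within 1.5 percentage points (violet / teal / amber / all alike)
* target at the end, in percent of the starting material charged, violet
* target at the end, in percent of the starting material charged, teal
* target at the end, in percent of the starting material charged, amber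

- I began with half-lives in teal at the charged concentrations, and the fastest rung was the pairing of starting material to side product B at 0.102 min. On the next rung starting material had a half-life of 0.26 min by its step with reagent. Below that, dissolved target had a half-life of 0.81 min against reagent. On the lowest rungs starting material had a half-life of 1.0 min by the quench and 3.8 min by its step to side product A.

- The top two rungs competed through c(starting material), so I kept one figure, 0.01052 M: the crossover concentration, the c(starting material) at which it goes to target and to side product B equally fast, with reagent held at its charge so that the step to target was pseudo-first-order. Above it, I reckoned, pairing wins; the share going to target, the selectivity, is the crossover over the crossover plus c(starting material).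

- For teal I summed that share as c(starting material) fell from its charge, and I let the target stand exposed to reagent for the whole run, keeping a fraction 0.425, which gave 17.8%.

- For violet I balanced the feed against both steps, which gave a steady 0.01472 M, above the crossover. I dated the target from the end of the feed, keeping a fraction 0.607, which gave 25.3%. That target before loss, 0.0163 M, lay below the solubility, so I left crystals out.

- For amber I let c(starting material) fall from its charge by pairing alone while c(reagent) rose steadily over the feed. Summing the step to target over the feed gave a share of 16.2% of the charge, and with the same age as in violet this gave 9.87%. My order put violet first.

- The forecast also chose violet, with 29% (25% to 33%) for violet, 21% (18% to 24%) for teal and 12.5% (10% to 16%) for amber, because “feeding starting material into excess reagent keeps its concentration low”. It stood above my violet, my teal and my amber.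

- The run put violet highest at 1.00 min, with 27.0% in violet, 20.3% in teal and 11.7% in amber. In violet, at the end of the feed at 0.417 min, c(starting material) stood at 0.0141 M, close to my 0.0147 M, with target at 21.9% and side product B at 31.1%; then, with reagent at 74.9% of its charge and falling, over-reaction product rose to 11.2%. The neighbour of amber with 0.17 M of reagent had a crossover of 0.0417 M, above the charge, and ended with side product B at 57.4% against amber's 68.8%, target at 4.25% and over-reaction product at 29.5%.

Its constants belong to no real substance; what happens was integrated by code.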